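**Retrosynthetic overview**

- Feature used: in ring C, C2 is a benzylic ether carbon (bonded to O1 and to C1' of ring B) and C3 lies alpha to the C4 ketone. The C2–C3 bond is therefore cut to a carbenoid at C3 (an aryl diazomethyl ketone on C4a) and one C–H bond of an O1–CH2–aryl ether.
- Ring C is the only ring made. It is closed late by an enantioselective rhodium-carbenoid C–H insertion that also sets C2; rings A and B enter as arenes.
- The diazoketone comes from the methyl ketone by detrifluoroacetylative diazo transfer. The acetyl group is placed by ortho-lithiation of the ring A benzyl ether at the carbon between O1 and O5.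
- Ring A comes from phloroglucinol: O1 is singled out as a TIPS ether and farnesyl is placed between the two MOM ethers of the symmetric arene, so it can only become C6. Ring B (from methyl 3,5-dihydroxybenzoate) is then attached to O1 by Mitsunobu etherification.
- The MOM ethers are exchanged for TIPS ethers before the diazo group is made, so one buffered fluoride step ends the synthesis.

Key step: step 12

Remark: the enantiomer of Rh2(PTTL)4, dirhodium tetrakis[N-phthaloyl-tert-leucinate], is chosen to give the 2S product.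

Abbreviations: farnesyl = (2E,6E)-3,7,11-trimethyldodeca-2,6,10-trien-1-yl; MOM = methoxymethyl; TIPS = triisopropylsilyl; TBS = tert-butyldimethylsilyl. Positions are given in flavanone numbering (O1, C2, C3, C4, C4a, C5–C8, C8a; ring B C1'–C6').

**Route**

Step 1
Reactants: 1 methyl 3,5-dihydroxybenzoate
Product: 2 methyl 3,5-bis(triisopropylsilyloxy)benzoate
Conditions: TIPSCl (2.3 equiv), imidazole (5 equiv), DMF, rt
Reagents that add atoms: triisopropylsilyl chloride, CC(C)[Si](Cl)(C(C)C)C(C)C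
Why: Imidazole-mediated O-silylation of phenols; TIPS is chosen because aryl TIPS ethers withstand i-Bu2AlH, n-BuLi and acidic methanolysis later in the route.

Step 2
Reactants: 2 methyl 3,5-bis(triisopropylsilyloxy)benzoate
Product: 3 [3,5-bis(triisopropylsilyloxy)phenyl]methanol
Conditions: i-Bu2AlH (2.5 equiv), CH2Cl2, −78 → 0 °C; aq Rochelle salt
Reagents that add atoms: none
Why: Hydride reduction of a benzoate ester to the benzyl alcohol, to which aryl silyl ethers are inert.

Step 3
Reactants: 4 phloroglucinol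
Product: 5 3,5-bis(methoxymethoxy)phenol
Conditions: MOMCl (2.0 equiv), i-Pr2NEt (2.2 equiv), DMF–CH2Cl2, 0 °C → rt; chromatography
Reagents that add atoms: chloromethyl methyl ether, COCCl
Why: Williamson-type acetal etherification; statistical bis-protection of the symmetric triol leaves one phenol free (the later O1), and the mono and tris ethers should be separable by chromatography.

Step 4
Reactants: 5 3,5-bis(methoxymethoxy)phenol
Product: 6 [3,5-bis(methoxymethoxy)phenoxy]triisopropylsilane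
Conditions: TIPSCl (1.2 equiv), imidazole (2.5 equiv), DMF, rt
Reagents that add atoms: triisopropylsilyl chloride, CC(C)[Si](Cl)(C(C)C)C(C)C
Why: Phenol silylation; the bulky, non-coordinating TIPS ether marks O1, shields both of its ortho positions in the next step and is later removed by fluoride without touching the MOM ethers.

Step 5
Reactants: 6 [3,5-bis(methoxymethoxy)phenoxy]triisopropylsilane; 7 (2E,6E)-farnesyl bromide
Product: 9 {4-farnesyl-3,5-bis(methoxymethoxy)phenoxy}triisopropylsilane, via aryllithium 8 (not isolated)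
Conditions: n-BuLi (1.1 equiv), THF, 0 °C; then CuI (10 mol %), 7 (1.1 equiv), −78 °C → rt
Reagents that add atoms: none
Why: Directed ortho-metalation should occur only at the C–H flanked by the two chelating MOM ethers (the other ring positions lie next to the TIPS ether), and copper-assisted SN2 coupling of the aryl anion with the primary allylic bromide keeps the E,E geometry.

Step 6
Reactants: 9 {4-farnesyl-3,5-bis(methoxymethoxy)phenoxy}triisopropylsilane
Product: 10 4-farnesyl-3,5-bis(methoxymethoxy)phenol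
Conditions: Bu4NF (1.1 equiv), THF, 0 °C; aq NH4Cl
Reagents that add atoms: none
Why: Fluoride cleavage of the aryl silyl ether frees the single phenol of a symmetric arene, with MOM ethers and olefins untouched.

Step 7
Reactants: 10 4-farnesyl-3,5-bis(methoxymethoxy)phenol; 3 [3,5-bis(triisopropylsilyloxy)phenyl]methanol
Product: 11 1-{[3,5-bis(triisopropylsilyloxy)phenyl]methoxy}-4-farnesyl-3,5-bis(methoxymethoxy)benzene
Conditions: PPh3 (1.3 equiv), DIAD (1.3 equiv), THF, 0 °C → rt
Reagents that add atoms: none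
Why: Mitsunobu etherification of a phenol with a primary benzylic alcohol under neutral conditions, so no base can cleave or shift the aryl silyl ethers; the only phenolic oxygen present becomes O1.

Step 8
Reactants: 11 1-{[3,5-bis(triisopropylsilyloxy)phenyl]methoxy}-4-farnesyl-3,5-bis(methoxymethoxy)benzene
Product: 13 1-[2-{[3,5-bis(triisopropylsilyloxy)phenyl]methoxy}-5-farnesyl-4,6-bis(methoxymethoxy)phenyl]ethan-1-one, via aryllithium 12 (not isolated)
Conditions: n-BuLi (1.2 equiv), THF, 0 °C; then MeC(O)N(OMe)Me (1.5 equiv), −78 → 0 °C; aq NH4Cl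
Reagents that add atoms: N-methoxy-N-methylacetamide, CC(=O)N(C)OC
Why: Directed ortho-metalation at the only free ring A position, which is activated jointly by the MOM and benzyloxy oxygens (as in the lithiation of 1,3-dialkoxybenzenes, benzyl ethers included), followed by Weinreb ketone synthesis, which stops at the ketone through the chelated tetrahedral adduct.

Step 9
Reactants: 13 1-[2-{[3,5-bis(triisopropylsilyloxy)phenyl]methoxy}-5-farnesyl-4,6-bis(methoxymethoxy)phenyl]ethan-1-one
Product: 14 1-[2-{[3,5-bis(triisopropylsilyloxy)phenyl]methoxy}-5-farnesyl-4,6-dihydroxyphenyl]ethan-1-one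
Conditions: conc. HCl (5 equiv), MeOH–THF (3:1), rt
Reagents that add atoms: none
Why: Acid-catalysed acetal exchange with methanol removes both MOM ethers as dimethoxymethane at a stage without a stereocentre; the benzyl ether, the aryl TIPS ethers and the trisubstituted olefins should tolerate dilute HCl in methanol at room temperature.

Step 10
Reactants: 14 1-[2-{[3,5-bis(triisopropylsilyloxy)phenyl]methoxy}-5-farnesyl-4,6-dihydroxyphenyl]ethan-1-one
Product: 15 1-[2-{[3,5-bis(triisopropylsilyloxy)phenyl]methoxy}-5-farnesyl-4,6-bis(triisopropylsilyloxy)phenyl]ethan-1-one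
Conditions: TIPSOTf (2.6 equiv), 2,6-lutidine (4 equiv), CH2Cl2, −78 → 0 °C
Reagents that add atoms: triisopropylsilyl trifluoromethanesulfonate, CC(C)[Si](OS(=O)(=O)C(F)(F)F)(C(C)C)C(C)C
Why: The silyl triflate silylates the free para phenol and the hindered, hydrogen-bonded ortho phenol faster at low temperature than it enolises the hindered ketone, so O5 and O7 carry groups with no C–H that a six-membered insertion could reach; any ring B phenol freed in step 9 is silylated again here.

Step 11
Reactants: 15 1-[2-{[3,5-bis(triisopropylsilyloxy)phenyl]methoxy}-5-farnesyl-4,6-bis(triisopropylsilyloxy)phenyl]ethan-1-one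
Product: 18 2-diazo-1-[2-{[3,5-bis(triisopropylsilyloxy)phenyl]methoxy}-5-farnesyl-4,6-bis(triisopropylsilyloxy)phenyl]ethan-1-one, via lithium enolate 16 (not isolated), via trifluoroacetyl ketone 17 (not isolated)
Conditions: LiN(SiMe3)2 (1.15 equiv), THF, −78 °C; CF3CO2CH2CF3 (1.3 equiv), −78 °C; aq NH4Cl; crude 17, then MsN3 (1.5 equiv), Et3N (1.5 equiv), H2O (1 equiv), MeCN, rt
Reagents that add atoms: methanesulfonyl azide, CS(=O)(=O)N=[N+]=[N-]
Why: Detrifluoroacetylative diazo transfer: a methyl ketone is not acidic enough for direct Regitz diazo transfer, so its kinetic enolate is first C-trifluoroacetylated to an activated 1,3-diketone, which takes the diazo group from the sulfonyl azide and loses the trifluoroacetyl group as the N-sulfonyl amide.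

Step 12
Reactants: 18 2-diazo-1-[2-{[3,5-bis(triisopropylsilyloxy)phenyl]methoxy}-5-farnesyl-4,6-bis(triisopropylsilyloxy)phenyl]ethan-1-one
Product: 19 (2S)-6-farnesyl-5,7-bis(triisopropylsilyloxy)-2-[3,5-bis(triisopropylsilyloxy)phenyl]chroman-4-one
Conditions: Rh2(PTTL)4 (2 mol %) of the handedness required for 19, 4 Å MS, CH2Cl2, 0 °C → rt, slow addition of 18 (final 0.01 M)
Reagents that add atoms: none
Why: Rh2(PTTL)4 expels N2 from 18 to give an electrophilic divalent-rhodium carbenoid at C3, which inserts in a concerted, asynchronous, hydride-transfer-like way into one benzylic C–H of the O1–CH2–aryl group and so forms the C2–C3 bond. The closest known reaction type is the enantioselective intramolecular C–H insertion of 2-alkoxyaryl alpha-diazoketones to chroman-4-ones under chiral carboxylates of divalent rhodium. Ring C closes in the six-membered (1,6-insertion) mode through C3, C4, C4a, C8a, O1 and C2, because O1 occupies the place where a five-ring insertion would need a C–H. C2 is the only new stereocentre and is set by the catalyst, whose phthalimido and tert-butyl groups should distinguish the two enantiotopic benzylic hydrogens; the neutral medium does not epimerise it afterwards. The step needs chemoselectivity for insertion over attack on O1 (oxonium ylide, then [1,2]-benzyl shift to a benzofuranone), on O5 and on the farnesyl olefins; this is favoured by the weak donor ability of the aryl ether oxygen conjugated with ring A, by the O5 silyl group, by the meta position of the farnesyl chain, which cannot reach C3 through a small ring, and by slow addition at high dilution.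

Step 13
Reactants: 19 (2S)-6-farnesyl-5,7-bis(triisopropylsilyloxy)-2-[3,5-bis(triisopropylsilyloxy)phenyl]chroman-4-one
Product: 20 (2S)-2-(3,5-dihydroxyphenyl)-5,7-dihydroxy-6-farnesylchroman-4-one
Conditions: Bu4NF (4.5 equiv), AcOH (4.5 equiv), THF, 0 °C → rt
Reagents that add atoms: none
Why: Fluoride cleaves the four aryl silyl ethers, and the acetic acid buffer keeps phenoxide and enolate concentrations low so that ring C does not open by retro-oxa-Michael reaction and C2 is not racemised; the meta hydroxyls of ring B cannot form a quinone methide.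

**Compound list**

1 | methyl 3,5-dihydroxybenzoate | COC(=O)c1cc(O)cc(O)c1 | starting material
2 | methyl 3,5-bis(triisopropylsilyloxy)benzoate | COC(=O)c1cc(O[Si](C(C)C)(C(C)C)C(C)C)cc(O[Si](C(C)C)(C(C)C)C(C)C)c1 | intermediate
3 | [3,5-bis(triisopropylsilyloxy)phenyl]methanol | OCc1cc(O[Si](C(C)C)(C(C)C)C(C)C)cc(O[Si](C(C)C)(C(C)C)C(C)C)c1 | intermediate
4 | phloroglucinol (benzene-1,3,5-triol) | Oc1cc(O)cc(O)c1 | starting material
5 | 3,5-bis(methoxymethoxy)phenol | COCOc1cc(O)cc(OCOC)c1 | intermediate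
6 | [3,5-bis(methoxymethoxy)phenoxy]triisopropylsilane | COCOc1cc(OCOC)cc(O[Si](C(C)C)(C(C)C)C(C)C)c1 | intermediate
7 | (2E,6E)-farnesyl bromide | CC(C)=CCC/C(C)=C/CC/C(C)=C/CBr | starting material
8 | [2,6-bis(methoxymethoxy)-4-(triisopropylsilyloxy)phenyl]lithium (formed in the flask) | [Li]c1c(OCOC)cc(O[Si](C(C)C)(C(C)C)C(C)C)cc1OCOC | intermediate
9 | {4-[(2E,6E)-farnesyl]-3,5-bis(methoxymethoxy)phenoxy}triisopropylsilane | CC(C)=CCC/C(C)=C/CC/C(C)=C/Cc1c(OCOC)cc(O[Si](C(C)C)(C(C)C)C(C)C)cc1OCOC | intermediate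
10 | 4-[(2E,6E)-farnesyl]-3,5-bis(methoxymethoxy)phenol | CC(C)=CCC/C(C)=C/CC/C(C)=C/Cc1c(OCOC)cc(O)cc1OCOC | intermediate
11 | 1-{[3,5-bis(triisopropylsilyloxy)phenyl]methoxy}-4-[(2E,6E)-farnesyl]-3,5-bis(methoxymethoxy)benzene | CC(C)=CCC/C(C)=C/CC/C(C)=C/Cc1c(OCOC)cc(OCc2cc(O[Si](C(C)C)(C(C)C)C(C)C)cc(O[Si](C(C)C)(C(C)C)C(C)C)c2)cc1OCOC | intermediate
12 | [2-{[3,5-bis(triisopropylsilyloxy)phenyl]methoxy}-5-[(2E,6E)-farnesyl]-4,6-bis(methoxymethoxy)phenyl]lithium (formed in the flask) | CC(C)=CCC/C(C)=C/CC/C(C)=C/Cc1c(OCOC)c([Li])c(OCc2cc(O[Si](C(C)C)(C(C)C)C(C)C)cc(O[Si](C(C)C)(C(C)C)C(C)C)c2)cc1OCOC | intermediate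
13 | 1-[2-{[3,5-bis(triisopropylsilyloxy)phenyl]methoxy}-5-[(2E,6E)-farnesyl]-4,6-bis(methoxymethoxy)phenyl]ethan-1-one | CC(C)=CCC/C(C)=C/CC/C(C)=C/Cc1c(OCOC)c(C(C)=O)c(OCc2cc(O[Si](C(C)C)(C(C)C)C(C)C)cc(O[Si](C(C)C)(C(C)C)C(C)C)c2)cc1OCOC | intermediate
14 | 1-[2-{[3,5-bis(triisopropylsilyloxy)phenyl]methoxy}-5-[(2E,6E)-farnesyl]-4,6-dihydroxyphenyl]ethan-1-one | CC(C)=CCC/C(C)=C/CC/C(C)=C/Cc1c(O)c(C(C)=O)c(OCc2cc(O[Si](C(C)C)(C(C)C)C(C)C)cc(O[Si](C(C)C)(C(C)C)C(C)C)c2)cc1O | intermediate
15 | 1-[2-{[3,5-bis(triisopropylsilyloxy)phenyl]methoxy}-5-[(2E,6E)-farnesyl]-4,6-bis(triisopropylsilyloxy)phenyl]ethan-1-one | CC(C)=CCC/C(C)=C/CC/C(C)=C/Cc1c(O[Si](C(C)C)(C(C)C)C(C)C)c(C(C)=O)c(OCc2cc(O[Si](C(C)C)(C(C)C)C(C)C)cc(O[Si](C(C)C)(C(C)C)C(C)C)c2)cc1O[Si](C(C)C)(C(C)C)C(C)C | intermediate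
16 | lithium enolate of 15 (formed in the flask) | CC(C)=CCC/C(C)=C/CC/C(C)=C/Cc1c(O[Si](C(C)C)(C(C)C)C(C)C)c(C(=C)O[Li])c(OCc2cc(O[Si](C(C)C)(C(C)C)C(C)C)cc(O[Si](C(C)C)(C(C)C)C(C)C)c2)cc1O[Si](C(C)C)(C(C)C)C(C)C | intermediate
17 | 4,4,4-trifluoro-1-[2-{[3,5-bis(triisopropylsilyloxy)phenyl]methoxy}-5-[(2E,6E)-farnesyl]-4,6-bis(triisopropylsilyloxy)phenyl]butane-1,3-dione (crude, used directly) | CC(C)=CCC/C(C)=C/CC/C(C)=C/Cc1c(O[Si](C(C)C)(C(C)C)C(C)C)c(C(=O)CC(=O)C(F)(F)F)c(OCc2cc(O[Si](C(C)C)(C(C)C)C(C)C)cc(O[Si](C(C)C)(C(C)C)C(C)C)c2)cc1O[Si](C(C)C)(C(C)C)C(C)C | intermediate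
18 | 2-diazo-1-[2-{[3,5-bis(triisopropylsilyloxy)phenyl]methoxy}-5-[(2E,6E)-farnesyl]-4,6-bis(triisopropylsilyloxy)phenyl]ethan-1-one | CC(C)=CCC/C(C)=C/CC/C(C)=C/Cc1c(O[Si](C(C)C)(C(C)C)C(C)C)c(C(=O)C=[N+]=[N-])c(OCc2cc(O[Si](C(C)C)(C(C)C)C(C)C)cc(O[Si](C(C)C)(C(C)C)C(C)C)c2)cc1O[Si](C(C)C)(C(C)C)C(C)C | intermediate
19 | (2S)-6-[(2E,6E)-farnesyl]-5,7-bis(triisopropylsilyloxy)-2-[3,5-bis(triisopropylsilyloxy)phenyl]chroman-4-one | CC(C)=CCC/C(C)=C/CC/C(C)=C/Cc1c(O[Si](C(C)C)(C(C)C)C(C)C)cc2c(c1O[Si](C(C)C)(C(C)C)C(C)C)C(=O)C[C@@H](c1cc(O[Si](C(C)C)(C(C)C)C(C)C)cc(O[Si](C(C)C)(C(C)C)C(C)C)c1)O2 | intermediate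
20 | (2S)-2-(3,5-dihydroxyphenyl)-5,7-dihydroxy-6-[(2E,6E)-3,7,11-trimethyldodeca-2,6,10-trien-1-yl]chroman-4-one | CC(C)=CCC/C(C)=C/CC/C(C)=C/Cc1c(O)cc2c(c1O)C(=O)C[C@@H](c1cc(O)cc(O)c1)O2 | target

**Step count and risks**

Total steps: 13. Longest linear sequence: 11 steps (steps 3 to 13, from phloroglucinol); ring B is made in 2 steps (steps 1 and 2) and joins at step 7.

The three steps most likely to fail:

1. Step 12 (carbenoid C–H insertion). The carbenoid may be captured by the lone pair of O1, giving an oxonium ylide and then a [1,2]-benzyl shift, faster than it inserts; or the catalyst may discriminate poorly between the two enantiotopic benzylic hydrogens. The fallback gives up the carbenoid and forms the C2–C1' bond instead, by known asymmetric conjugate addition to a chromone. It sets out from phenol 10 and comes back to the route at target 20.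
   - Magnesium-mediated ortho-formylation of 10 (MgCl2, Et3N, paraformaldehyde, MeCN, reflux) should give the salicylaldehyde 3-farnesyl-6-hydroxy-2,4-bis(methoxymethoxy)benzaldehyde F1.
   - MeMgBr (3 equiv, THF, 0 °C) then gives the carbinol 1-[3-farnesyl-6-hydroxy-2,4-bis(methoxymethoxy)phenyl]ethanol F2, and MnO2 in CH2Cl2 oxidises it to the o-hydroxyacetophenone 1-[3-farnesyl-6-hydroxy-2,4-bis(methoxymethoxy)phenyl]ethanone F3.
   - Condensation with Me2NCH(OMe)2 (toluene, 90 °C) gives the enaminone (E)-3-(dimethylamino)-1-[3-farnesyl-6-hydroxy-2,4-bis(methoxymethoxy)phenyl]prop-2-en-1-one F4, which closes under AcOH, with loss of dimethylamine, to 6-farnesyl-5,7-bis(methoxymethoxy)chromone F5.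
   - Conjugate addition of purchased [3,5-bis(tert-butyldimethylsilyloxy)phenyl]boronic acid under Pd(OCOCF3)2 and the enantiomer of the t-BuPyOx ligand that leads to 2S (NH4PF6, H2O, ClCH2CH2Cl, 60 °C) sets C2 and gives (2S)-6-farnesyl-5,7-bis(methoxymethoxy)-3',5'-bis(tert-butyldimethylsilyloxy)flavanone F6.
   - 3 M HCl in MeOH at 45 °C then cleaves the two MOM ethers and the two aryl silyl ethers to give 20.

2. Step 8 (ortho-lithiation and acetylation). n-BuLi may remove a proton from the benzylic O–CH2 group (followed by Wittig rearrangement) or from the allylic, benzylic CH2 of the farnesyl chain between the two MOM ethers, instead of the ring C–H. The fallback makes the same aryl anion without any deprotonation. It sets out from 11: NBS (1.0 equiv, CH2Cl2, −78 °C) should brominate the single free position of the very electron-rich ring A faster than it attacks the olefins, giving the aryl bromide 2-bromo-1-{[3,5-bis(triisopropylsilyloxy)phenyl]methoxy}-4-farnesyl-3,5-bis(methoxymethoxy)benzene F7. Bromine–lithium exchange with n-BuLi in THF at −78 °C then comes back to the route at aryllithium 12, which is acetylated to 13 as in step 8.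

3. Step 11 (diazo transfer). The lithium enolate may take over the silyl group from the neighbouring O5 (O to O silyl migration), or the hindered enolate may be trifluoroacetylated incompletely or on oxygen, so that the diazo transfer fails. The fallback avoids any enolate. It sets out from 15: heating with Me2NCH(OMe)2 (neat, 100 °C) gives the enaminone (E)-3-(dimethylamino)-1-[2-{[3,5-bis(triisopropylsilyloxy)phenyl]methoxy}-5-farnesyl-4,6-bis(triisopropylsilyloxy)phenyl]prop-2-en-1-one F8. Its known reaction with MsN3 (MeCN, rt), by cycloaddition and cycloreversion, gives the diazoketone and an N-sulfonylformamidine, and the route is rejoined at 18.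

**Further compounds**

F1 | step 12 | 3-[(2E,6E)-farnesyl]-6-hydroxy-2,4-bis(methoxymethoxy)benzaldehyde | CC(C)=CCC/C(C)=C/CC/C(C)=C/Cc1c(OCOC)cc(O)c(C=O)c1OCOC
F2 | step 12 | 1-{3-[(2E,6E)-farnesyl]-6-hydroxy-2,4-bis(methoxymethoxy)phenyl}ethan-1-ol (racemic) | CC(C)=CCC/C(C)=C/CC/C(C)=C/Cc1c(OCOC)cc(O)c(C(C)O)c1OCOC
F3 | step 12 | 1-{3-[(2E,6E)-farnesyl]-6-hydroxy-2,4-bis(methoxymethoxy)phenyl}ethan-1-one | CC(C)=CCC/C(C)=C/CC/C(C)=C/Cc1c(OCOC)cc(O)c(C(C)=O)c1OCOC
F4 | step 12 | (2E)-3-(dimethylamino)-1-{3-[(2E,6E)-farnesyl]-6-hydroxy-2,4-bis(methoxymethoxy)phenyl}prop-2-en-1-one | CC(C)=CCC/C(C)=C/CC/C(C)=C/Cc1c(OCOC)cc(O)c(C(=O)/C=C/N(C)C)c1OCOC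
F5 | step 12 | 6-[(2E,6E)-farnesyl]-5,7-bis(methoxymethoxy)-4H-chromen-4-one | CC(C)=CCC/C(C)=C/CC/C(C)=C/Cc1c(OCOC)cc2occc(=O)c2c1OCOC
F6 | step 12 | (2S)-2-[3,5-bis(tert-butyldimethylsilyloxy)phenyl]-6-[(2E,6E)-farnesyl]-5,7-bis(methoxymethoxy)chroman-4-one | CC(C)=CCC/C(C)=C/CC/C(C)=C/Cc1c(OCOC)cc2c(c1OCOC)C(=O)C[C@@H](c1cc(O[Si](C)(C)C(C)(C)C)cc(O[Si](C)(C)C(C)(C)C)c1)O2
F7 | step 8 | 2-bromo-1-{[3,5-bis(triisopropylsilyloxy)phenyl]methoxy}-4-[(2E,6E)-farnesyl]-3,5-bis(methoxymethoxy)benzene | CC(C)=CCC/C(C)=C/CC/C(C)=C/Cc1c(OCOC)c(Br)c(OCc2cc(O[Si](C(C)C)(C(C)C)C(C)C)cc(O[Si](C(C)C)(C(C)C)C(C)C)c2)cc1OCOC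
F8 | step 11 | (2E)-3-(dimethylamino)-1-[2-{[3,5-bis(triisopropylsilyloxy)phenyl]methoxy}-5-[(2E,6E)-farnesyl]-4,6-bis(triisopropylsilyloxy)phenyl]prop-2-en-1-one | CC(C)=CCC/C(C)=C/CC/C(C)=C/Cc1c(O[Si](C(C)C)(C(C)C)C(C)C)c(C(=O)/C=C/N(C)C)c(OCc2cc(O[Si](C(C)C)(C(C)C)C(C)C)cc(O[Si](C(C)C)(C(C)C)C(C)C)c2)cc1O[Si](C(C)C)(C(C)C)C(C)C
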